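**Retrosynthetic overview**
1. The last operation is a fourfold O-demethylation of 1,2-bis(2,3,6-tribromo-4,5-dimethoxyphenyl)ethane. Nothing else needs adjusting after the coupling.
2. The key disconnection is the central CH2–CH2 bond. It is made by anodic decarboxylative homocoupling (Kolbe electrolysis) of two molecules of 2-(2,3,6-tribromo-4,5-dimethoxyphenyl)acetic acid, in which CO2H acts as a traceless activating group that leaves as CO2.
3. This acid comes from commercial 3,4-dihydroxyphenylacetic acid by threefold ring bromination, then O-methylation.
4. Enabling feature: the molecule is two identical halves joined at the ethane bridge. Each bridge carbon sits on a fully substituted benzene ring, between C2–Br and C6–Br and para to a C4 oxygen that C3–Br and the C5 oxygen twist out of conjugation. The benzylic radical is therefore electron-poor, blocked at every ring carbon, and free to react only at its CH2 carbon.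
5. No ring is formed in the route. Both benzene rings are carried intact from the starting material.

Key step: step 3

Remark on the chemistry: the target SMILES holds no stereocentre, no stereogenic double bond and no configurationally stable axis. The compound is achiral, so no step needs stereocontrol.

Step 1
Reactants: 1 3,4-dihydroxyphenylacetic acid
Product: 2 2-(2,3,6-tribromo-4,5-dihydroxyphenyl)acetic acid
Conditions: Br2 (excess, about 4 equiv), AcOH, rt to 55 °C; work-up with aq NaHSO3
Reagents that add atoms: bromine, BrBr
Why: Electrophilic aromatic bromination should fill all three free ring positions, since each is ortho or para to a free hydroxyl group (C2 ortho to 3-OH, C5 ortho to 4-OH, C6 para to 3-OH) as in the exhaustive bromination of catechol and 4-alkylcatechols, while the side chain is not enolised in AcOH, the reductive work-up should return any o-quinone to the catechol, and no stereocentre is formed.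

Step 2
Reactants: 2 2-(2,3,6-tribromo-4,5-dihydroxyphenyl)acetic acid
Product: 4 2-(2,3,6-tribromo-4,5-dimethoxyphenyl)acetic acid, via methyl ester 3 (not isolated)
Conditions: MeI, K2CO3, acetone, reflux, N2; filter and evaporate; NaOH, MeOH–H2O, 50 °C; then aq HCl
Reagents that add atoms: iodomethane, CI; sodium hydroxide, [Na+].[OH-]
Why: Williamson-type O-methylation of the two acidic bromophenol groups and of the carboxylate, followed by ester saponification in the same flask, is the classical methylation–saponification sequence for phenolic acids, and the weak base in acetone should keep C-methylation of the arylacetate away while aryl bromides and aryl methyl ethers are inert to aqueous hydroxide at this temperature.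

Step 3
Reactants: 4 2-(2,3,6-tribromo-4,5-dimethoxyphenyl)acetic acid (two molecules)
Product: 6 1,2-bis(2,3,6-tribromo-4,5-dimethoxyphenyl)ethane, via benzylic radical 5 (not isolated)
Conditions: smooth Pt anode, large-area Pt cathode, undivided cell, NaOMe (0.1 equiv), MeOH–pyridine (4:1), no added supporting salt, constant current (about 0.2 A cm⁻² at the anode), 10–20 °C, until the acid is consumed
Reagents that add atoms: none
Why: Kolbe electrolysis, the anodic decarboxylative radical homocoupling that turns phenylacetic acids into bibenzyls: the carboxylate of 4 gives up one electron at the platinum anode and loses CO2 to give the primary benzylic radical 5, which builds up at the electrode surface at high current density and dimerises at its exocyclic carbon to 6, while the carboxyl protons are discharged as H2 at the cathode. The selectivity that decides the step is radical coupling against a second electron transfer to the benzylic cation (Hofer–Moest path with solvent capture), the usual fate of alkoxy-substituted arylacetic acids; here the three ring bromines withdraw electron density and the C4 methoxy group para to the radical centre is turned out of the ring plane by C3–Br and C5–OMe, so 5 should be no easier to oxidise than the parent benzyl radical, and weak neutralisation, a smooth Pt anode and the absence of foreign anions favour the radical path further. Site selectivity is secured because the ring carbons that share the spin (C2, C4, C6) all carry Br or OMe, so head-to-ring coupling could only give crowded, non-aromatisable cyclohexadienes that revert, and only the CH2–CH2 union is productive. Chemoselectivity follows from the oxidative manifold: the six aryl C–Br bonds are inert at the anode, the brominated ring with its twisted methoxy groups has a raised oxidation potential and is kept from the anode by the adsorbed carboxylate layer, and at a platinum cathode proton discharge from free acid and methanol should run well positive of polybromoarene reduction, which is the reason to prefer this coupling to a metal-mediated Wurtz reaction. No ring is closed and no stereocentre is formed. In one operation the step removes the activating carboxyl groups tracelessly and delivers the whole C14 skeleton with all six bromines and all four oxygens in place from a precursor of half the size.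

Step 4
Reactants: 6 1,2-bis(2,3,6-tribromo-4,5-dimethoxyphenyl)ethane
Product: 7 1,2-bis(2,3,6-tribromo-4,5-dihydroxyphenyl)ethane (target)
Conditions: BBr3 (excess), CH2Cl2, 0 °C to rt, N2; then ice-water
Reagents that add atoms: none
Why: BBr3-mediated aryl methyl ether cleavage (boron coordination at oxygen, bromide attack at the methyl carbon, hydrolysis of the B–O bonds on work-up) is the standard final deprotection of polybrominated veratrole units and should leave the aryl C–Br bonds and the saturated bridge untouched.

**Compound list**
1 | 3,4-dihydroxyphenylacetic acid | OC(=O)Cc1ccc(O)c(O)c1 | starting material
2 | 2-(2,3,6-tribromo-4,5-dihydroxyphenyl)acetic acid | OC(=O)Cc1c(Br)c(Br)c(O)c(O)c1Br | intermediate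
3 | methyl 2-(2,3,6-tribromo-4,5-dimethoxyphenyl)acetate (not isolated) | COC(=O)Cc1c(Br)c(Br)c(OC)c(OC)c1Br | intermediate
4 | 2-(2,3,6-tribromo-4,5-dimethoxyphenyl)acetic acid | OC(=O)Cc1c(Br)c(Br)c(OC)c(OC)c1Br | intermediate
5 | (2,3,6-tribromo-4,5-dimethoxyphenyl)methyl radical (not isolated) | [CH2]c1c(Br)c(Br)c(OC)c(OC)c1Br | intermediate
6 | 1,2-bis(2,3,6-tribromo-4,5-dimethoxyphenyl)ethane (achiral) | COc1c(OC)c(Br)c(CCc2c(Br)c(OC)c(OC)c(Br)c2Br)c(Br)c1Br | intermediate
7 | 1,2-bis(2,3,6-tribromo-4,5-dihydroxyphenyl)ethane (achiral) | Oc1c(O)c(Br)c(CCc2c(Br)c(O)c(O)c(Br)c2Br)c(Br)c1Br | target

Total step count: 4
Longest linear sequence: 4 steps (1 to 7). Both halves of the coupling come from the same batch of 4.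

**Steps most likely to fail**

Step 3 (key step).
- What may go wrong: a second electron transfer from the benzylic radical at the anode, with capture of the cation by methanol or pyridine, and fouling of the anode by the sparingly soluble coupling product.
- Fallback: the same bond is reached reductively from a benzylic halide. Setting out from 4, a silver-catalysed Hunsdiecker-type bromodecarboxylation (AgOTf/1,10-phenanthroline cat., dibromoisocyanuric acid, 1,2-dichloroethane, gentle warming) should give 2,3,6-tribromo-4,5-dimethoxybenzyl bromide F1. The ring has no free position, so only the carboxyl group can react. A titanocene(III)-mediated Wurtz-type homocoupling follows (substoichiometric Cp2TiCl2, Mn dust, THF, rt). This single-electron reductant abstracts benzylic but not aryl halogen, and the coupling comes back to the route at 6.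

Step 1.
- What may go wrong: ipso attack of bromine at the ring carbon para to the 4-hydroxyl group followed by loss of CO2 from the free acid, stalling before the third bromination at the hindered position between side chain and hydroxyl, and oxidation of the catechol by excess bromine.
- Fallback: the free carboxyl group is masked before the halogenation. Setting out from 1, Fischer esterification (MeOH, cat. H2SO4, reflux) should give methyl 2-(3,4-dihydroxyphenyl)acetate F2. Exhaustive bromination (Br2, AcOH, then aq NaHSO3) should give methyl 2-(2,3,6-tribromo-4,5-dihydroxyphenyl)acetate F3. F3 cannot fragment with loss of CO2 and is easier to purify than the polar acid. O-methylation (MeI, K2CO3, acetone, reflux) comes back to the route at 3, which is saponified as in step 2.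

Step 4.
- What may go wrong: incomplete fourfold ether cleavage, because the hexabromide and its partly cleaved boron complexes drop out of CH2Cl2, and air oxidation of the catechol units during work-up.
- Fallback: the protecting group is changed to one that leaves by mild acid solvolysis.
  - Setting out from 2, MOMCl and K2CO3 in acetone should give methoxymethyl 2-[2,3,6-tribromo-4,5-bis(methoxymethoxy)phenyl]acetate F4.
  - Saponification (NaOH, MeOH–H2O, then cold dilute HCl to pH 4) should give 2-[2,3,6-tribromo-4,5-bis(methoxymethoxy)phenyl]acetic acid F5.
  - Kolbe electrolysis under the conditions of step 3 should give 1,2-bis[2,3,6-tribromo-4,5-bis(methoxymethoxy)phenyl]ethane F6.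
  - Acetal exchange (cat. HCl, MeOH, 40 °C, N2) comes back to the route at 7.

**Further compounds**
F1 | step 3 | 2,3,6-tribromo-4,5-dimethoxybenzyl bromide | BrCc1c(Br)c(Br)c(OC)c(OC)c1Br
F2 | step 1 | methyl 2-(3,4-dihydroxyphenyl)acetate | COC(=O)Cc1ccc(O)c(O)c1
F3 | step 1 | methyl 2-(2,3,6-tribromo-4,5-dihydroxyphenyl)acetate | COC(=O)Cc1c(Br)c(Br)c(O)c(O)c1Br
F4 | step 4 | methoxymethyl 2-[2,3,6-tribromo-4,5-bis(methoxymethoxy)phenyl]acetate | COCOC(=O)Cc1c(Br)c(Br)c(OCOC)c(OCOC)c1Br
F5 | step 4 | 2-[2,3,6-tribromo-4,5-bis(methoxymethoxy)phenyl]acetic acid | OC(=O)Cc1c(Br)c(Br)c(OCOC)c(OCOC)c1Br
F6 | step 4 | 1,2-bis[2,3,6-tribromo-4,5-bis(methoxymethoxy)phenyl]ethane | COCOc1c(OCOC)c(Br)c(CCc2c(Br)c(OCOC)c(OCOC)c(Br)c2Br)c(Br)c1Br
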